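**Retrosynthetic overview**
- Gardenin E ⇐ one-pot BCl3 deprotection of its 3',5'-di-O-benzyl-5-O-methyl ether; the 5-OMe is cleaved selectively by chelation to the C4 carbonyl.
- Ring C (the pyranone) is the only ring built, and it is built last: Rh(III)-catalysed aldehyde C–H activation/annulation of a salicylaldehyde with an aroyl sulfoxonium ylide forms C4–C3 (carbene insertion) and then O1–C2 (cyclodehydration). This replaces the usual Baker–Venkataraman or chalcone route.
- Ring A is bought as an arene: 2-hydroxy-3,4,5,6-tetramethoxybenzaldehyde ⇐ ortho-formylation of 2,3,4,5-tetramethoxyphenol ⇐ lithiation/borylation/oxidation of symmetric 1,2,3,4-tetramethoxybenzene.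
- Ring B is bought as an arene: the sulfoxonium ylide ⇐ methyl 3,5-bis(benzyloxy)-4-methoxybenzoate ⇐ methyl 3,5-dihydroxy-4-methoxybenzoate.

Assumption: Gardenin E has no stereocentre and no stereogenic double bond, so "the single enantiomer given" is taken as the achiral compound exactly as drawn; no step creates a stereocentre.

**Step 1**
Reactants: 1 1,2,3,4-tetramethoxybenzene
Product: 4 2,3,4,5-tetramethoxyphenol, via aryllithium 2 (not isolated), via dimethyl arylboronate 3 (not isolated)
Conditions: n-BuLi, TMEDA, THF, 0 °C; B(OMe)3, −78 °C → rt; then AcOH, 30% aq. H2O2, 0 °C → rt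
Reagents that add atoms: hydrogen peroxide, OO (phenol oxygen of 4); n-butyllithium, [Li]CCCC (Li of 2 only); trimethyl borate, COB(OC)OC (B(OMe)2 of 3 only)
Why: Methoxy-directed ortho-metalation (the two free ring positions are equivalent by symmetry), borylation of the aryllithium, and oxidative 1,2-aryl shift from boron to oxygen (boronate oxidation) give the phenol as a single regioisomer.

**Step 2**
Reactants: 4 2,3,4,5-tetramethoxyphenol
Product: 6 2-hydroxy-3,4,5,6-tetramethoxybenzaldehyde, via salicyl alcohol 5 (not isolated)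
Conditions: MgCl2, Et3N, (CH2O)n, MeCN, reflux; 1 M HCl work-up
Reagents that add atoms: paraformaldehyde (as formaldehyde), C=O
Why: Casnati–Skattebøl ortho-formylation: the magnesium phenoxide delivers formaldehyde to the only free ring position, and the resulting salicyl alkoxide 5 is oxidised by a second formaldehyde through Oppenauer-type hydride transfer.

**Step 3**
Reactants: 7 methyl 3,5-dihydroxy-4-methoxybenzoate
Product: 8 methyl 3,5-bis(benzyloxy)-4-methoxybenzoate
Conditions: BnBr, K2CO3, DMF, 60 °C
Reagents that add atoms: benzyl bromide, BrCc1ccccc1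
Why: Williamson ether synthesis on both phenols, which are the only acidic sites; the ester and the 4-OMe are untouched.

**Step 4**
Reactants: 8 methyl 3,5-bis(benzyloxy)-4-methoxybenzoate
Product: 9 1-[3,5-bis(benzyloxy)-4-methoxyphenyl]-2-[dimethyl(oxo)-λ6-sulfanylidene]ethan-1-one
Conditions: Me3S(O)I, KOtBu, THF, reflux; then 8, 0 °C → reflux
Reagents that add atoms: trimethylsulfoxonium iodide, C[S+](C)(C)=O.[I-] (reacts as dimethylsulfoxonium methylide, C=S(C)(C)=O)
Why: Corey–Chaykovsky-type C-acylation of dimethylsulfoxonium methylide by the benzoate ester (addition–elimination of methoxide), with excess ylide deprotonating the product to the stabilised β-keto sulfoxonium ylide; benzyl and methyl ethers are inert to the base.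

**Step 5**
Reactants: 6 2-hydroxy-3,4,5,6-tetramethoxybenzaldehyde; 9 1-[3,5-bis(benzyloxy)-4-methoxyphenyl]-2-[dimethyl(oxo)-λ6-sulfanylidene]ethan-1-one
Product: 11 2-[3,5-bis(benzyloxy)-4-methoxyphenyl]-5,6,7,8-tetramethoxy-4H-chromen-4-one, via beta-diketone 10 (not isolated)
Conditions: [Cp*RhCl2]2 (4 mol%), AgSbF6 (16 mol%), NaOAc (0.5 equiv), PivOH (1 equiv), DCE, 100 °C; then TsOH·H2O (cat.), 80 °C
Reagents that add atoms: none
Why: Rh(III)-catalysed phenoxide-directed aldehyde C–H activation gives a five-membered acyl-rhodacycle that takes up ylide 9 as a carbene equivalent (loss of DMSO, migratory insertion, protodemetalation; C–H acylmethylation) to give β-diketone 10, which undergoes acid-catalysed cyclodehydration onto the aroyl ketone to close the chromen-4-one; this is the known salicylaldehyde/sulfoxonium ylide annulation to chromones, applied here to a hindered, electron-rich aldehyde.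

**Step 6**
Reactants: 11 2-[3,5-bis(benzyloxy)-4-methoxyphenyl]-5,6,7,8-tetramethoxy-4H-chromen-4-one
Product: 12 Gardenin E, 2-(3,5-dihydroxy-4-methoxyphenyl)-5-hydroxy-6,7,8-trimethoxy-4H-chromen-4-one
Conditions: BCl3 (8 equiv), C6HMe5 (6 equiv), CH2Cl2, −78 → 0 °C; aq. HCl work-up
Reagents that add atoms: none
Why: Lewis-acid ether cleavage: BCl3 removes aryl benzyl ethers at −78 °C (benzyl cation trapped by pentamethylbenzene, Friedel–Crafts) and on warming cleaves only the 5-OMe, which sits in a six-membered boron chelate with the C4 carbonyl (SN2 by chloride on methyl), while the non-chelated 6-, 7-, 8- and 4'-OMe groups persist at ≤0 °C.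

**Compound list**
1 | 1,2,3,4-tetramethoxybenzene | COc1ccc(OC)c(OC)c1OC | starting material
2 | (2,3,4,5-tetramethoxyphenyl)lithium | [Li]c1cc(OC)c(OC)c(OC)c1OC | intermediate (not isolated)
3 | dimethyl (2,3,4,5-tetramethoxyphenyl)boronate | COB(OC)c1cc(OC)c(OC)c(OC)c1OC | intermediate (not isolated)
4 | 2,3,4,5-tetramethoxyphenol | COc1cc(O)c(OC)c(OC)c1OC | intermediate
5 | 2-(hydroxymethyl)-3,4,5,6-tetramethoxyphenol (salicyl alcohol, formed as its magnesium salt) | OCc1c(O)c(OC)c(OC)c(OC)c1OC | intermediate (not isolated)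
6 | 2-hydroxy-3,4,5,6-tetramethoxybenzaldehyde | O=Cc1c(O)c(OC)c(OC)c(OC)c1OC | intermediate
7 | methyl 3,5-dihydroxy-4-methoxybenzoate | COC(=O)c1cc(O)c(OC)c(O)c1 | starting material
8 | methyl 3,5-bis(benzyloxy)-4-methoxybenzoate | COC(=O)c1cc(OCc2ccccc2)c(OC)c(OCc2ccccc2)c1 | intermediate
9 | 1-[3,5-bis(benzyloxy)-4-methoxyphenyl]-2-[dimethyl(oxo)-λ6-sulfanylidene]ethan-1-one | COc1c(OCc2ccccc2)cc(C(=O)C=S(C)(C)=O)cc1OCc1ccccc1 | intermediate
10 | 1-[3,5-bis(benzyloxy)-4-methoxyphenyl]-3-(2-hydroxy-3,4,5,6-tetramethoxyphenyl)propane-1,3-dione | COc1c(OCc2ccccc2)cc(C(=O)CC(=O)c2c(O)c(OC)c(OC)c(OC)c2OC)cc1OCc1ccccc1 | intermediate (not isolated)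
11 | 2-[3,5-bis(benzyloxy)-4-methoxyphenyl]-5,6,7,8-tetramethoxy-4H-chromen-4-one | COc1c(OCc2ccccc2)cc(-c2cc(=O)c3c(OC)c(OC)c(OC)c(OC)c3o2)cc1OCc1ccccc1 | intermediate
12 | Gardenin E, 2-(3,5-dihydroxy-4-methoxyphenyl)-5-hydroxy-6,7,8-trimethoxy-4H-chromen-4-one | COc1c(O)cc(-c2cc(=O)c3c(O)c(OC)c(OC)c(OC)c3o2)cc1O | target

**Totals**
Total step count: 6. Longest linear sequence: 4 steps (1 → 4 → 6 → 11 → 12, or 7 → 8 → 9 → 11 → 12).

**Steps most likely to fail, with fallbacks**

Step 5 (Rh(III) C–H annulation). The aldehyde is flanked by OH and OMe, so the acyl-rhodium may decarbonylate or insert slowly, and the ylide can self-couple. The fallback sets out from compound 4 and comes back to the route at compound 10. Phenol 4 is C-acetylated at its only free ring position with AcOH/BF3·OEt2 at 90 °C to give 1-(2-hydroxy-3,4,5,6-tetramethoxyphenyl)ethan-1-one F1. Its dianion (LiHMDS, 3.3 equiv, THF, −78 °C) is C-acylated by ester 8 in a Claisen condensation to give β-diketone 10. This is cyclodehydrated with catalytic TsOH as in the second stage of step 5 to give 11.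

Step 6 (one-pot triple dealkylation). Over-demethylation at the 6-OMe next to the boron chelate, or at the 4'-OMe flanked by two boron-bound oxygens, is possible if the mixture warms. The fallback sets out from compound 11 and comes back at compound 12, with the order reversed and the two events made orthogonal. Chelation-specific demethylation with MgI2·OEt2 in toluene at 80 °C removes only the 5-O-methyl and leaves the benzyl ethers, giving 2-[3,5-bis(benzyloxy)-4-methoxyphenyl]-5-hydroxy-6,7,8-trimethoxy-4H-chromen-4-one F2. Neutral hydrogenolysis (H2, 1 atm, 10% Pd/C, EtOAc/MeOH, rt) then frees the two B-ring phenols to give 12 without exposing them to any Lewis acid.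

Step 1 (lithiation/borylation/oxidation). Incomplete lithiation or over-oxidation of the very electron-rich phenol can lower the yield. The fallback sets out from compound 1 and comes back at compound 4, replacing metalation by electrophilic substitution. Rieche formylation (Cl2CHOMe, TiCl4, CH2Cl2, −10 °C; one product by symmetry) gives 2,3,4,5-tetramethoxybenzaldehyde F3. Baeyer–Villiger (Dakin-type) oxidation with mCPBA in CH2Cl2 gives 2,3,4,5-tetramethoxyphenyl formate F4. Methanolysis with K2CO3/MeOH releases phenol 4.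

**Further compounds**
F1 | step 5 | 1-(2-hydroxy-3,4,5,6-tetramethoxyphenyl)ethan-1-one | CC(=O)c1c(O)c(OC)c(OC)c(OC)c1OC
F2 | step 6 | 2-[3,5-bis(benzyloxy)-4-methoxyphenyl]-5-hydroxy-6,7,8-trimethoxy-4H-chromen-4-one | COc1c(OCc2ccccc2)cc(-c2cc(=O)c3c(O)c(OC)c(OC)c(OC)c3o2)cc1OCc1ccccc1
F3 | step 1 | 2,3,4,5-tetramethoxybenzaldehyde | COc1cc(C=O)c(OC)c(OC)c1OC
F4 | step 1 | 2,3,4,5-tetramethoxyphenyl formate | COc1cc(OC=O)c(OC)c(OC)c1OC
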